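## Structural features

The target 10 is a 2,2-dimethyl-2H-chromene in which a benzene ring (ring A) is fused along C4a–C8a to a pyran ring (ring B) made of O1, the quaternary C2 with its two methyl groups, and the C3=C4 double bond. Ring A is pentasubstituted: hydroxyl at C5, a 3-oxo-3-phenylpropanoyl chain at C6, methoxy at C7 and the only aromatic hydrogen at C8, so the acyl carbon sits between hydroxyl and methoxy and para to the carbon that bears the ring oxygen. There is no stereocentre, since C2 carries two identical methyl groups, and so no stereochemical relationship has to be set or preserved. The side chain is an ortho-hydroxyaryl 1,3-diketone that should exist largely as the enol chelated to the C5 hydroxyl; it is the most fragile part, because acid closes it onto the C5 oxygen to give a flavone and hard nucleophiles can cleave it by retro-Claisen reaction. The C3=C4 bond is an electron-rich styrene-type alkene that is sensitive to acid, oxidants and light, and the phenol is oxidisable. The real difficulty is regiochemical: on a phloroglucinol-type ring with two free CH positions and two hydroxyls, ring B must be built on exactly one carbon (the future C4a, between the hydroxyls) and one oxygen (the hydroxyl para to the acyl group). The key step uses the fact that C4 is a lone carbon joining C4a to the C3–C2(CH3)2–O1 unit, so that ring B can be put together from formaldehyde (C4) and isobutene (C3, C2 and both methyl groups) on the O–C8a–C4a edge of an acetophenone that already carries the full ring A pattern; as C4 is an sp2 CH in 10, the cycloadduct is a chroman and one dehydrogenation has to follow.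

## Logic of the disconnections

Disconnection of 10 into 7 and 8. The bond cut lies between the central CH2 of the 1,3-dicarbonyl chain and the benzoyl carbonyl carbon. This is the Claisen retron, and cutting there postpones the acid-sensitive, enolisable diketone to the very last step. Seven carbons leave as 8 and what remains is 7, a methyl ketone. The forward step must acylate on carbon a methyl ketone that carries a free ortho-hydroxyl, so it has to pass through 9 with at least three equivalents of base (the product is more acidic than 7) and end with a non-acidic quench.

Disconnection of 7 into 6. No skeletal bond is cut; two hydrogens are added back across C3=C4. The saturated pyran is the retron of a (4+2) cycloaddition with a plain alkene, which the chromene itself is not. The gain is access to a three-component ring construction at the price of one oxidation. The forward step must remove hydride from the benzylic C4 selectively in the presence of a free phenol, a methyl ketone and an aryl methyl ether.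

Disconnection of 6 into 5 and 3. C4–C3 and O1–C2 are cut in a retro-hetero-Diels–Alder sense. This removes ring B in one operation and leaves 5 as the heterodiene and 3 as the four-carbon alkene. The forward step must place the tertiary carbon of 3 on oxygen and must capture the transient 5 faster than 5 reacts with other nucleophiles in the mixture.

Disconnection of 5 through 4 into 1 and 2. 5 is 4 less water, and 4 is cut at C4a–C4 back to 1 and the one-carbon unit 2. This reaches a purchasable arene with the complete C5/C6/C7 pattern of ring A, so nothing has to be prepared before the key step. The forward step must hydroxymethylate the carbon between the two hydroxyls and not the other free CH, and must engage the hydroxyl para to the acetyl group and not the chelated one. For that reason 1 is used unprotected: the hydrogen bond of its ortho-hydroxyl is the control element, and any protecting group would remove it and add steps.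

## Other disconnections considered

Alternative 1: The cut is at C5–O and at the C6–carbonyl bond, so that C5 and C6 become the two ends of an aryne and the phenol oxygen and the whole side chain come from a carboxylic acid. The key step would give A1 from the silyl triflate A2 and the acid A3: fluoride would trigger 1,2-elimination of A2, the carboxylate of A3 would add through oxygen at C5, and the C6 aryl anion would take the acyl group from the aryl ester just formed. Hydrolysis of the dioxolane of A1 would then give 10.

In its favour, hydroxyl and acyl group arrive on adjacent carbons in one event, so their ortho relationship is a mechanistic necessity, and the complete side chain is delivered convergently. On both points it is better than the chosen plan, which needs a late Claisen condensation. The C7 methoxy group should polarise the aryne so that oxygen adds at C5, a control that is the equal of the chelation control used in the chosen plan.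

Against it:
- A2 needs a multistep preparation (pyran annulation, directed ortho-silylation, triflation), and A3 must be made and masked.
- Protonation of the hindered C6 anion by the acid (simple O–H insertion) competes with acyl transfer.
- The aryne can be intercepted by the C3=C4 bond of a second molecule.
- The final unmasking needs aqueous acid beside an acid-sensitive chromene and a diketone prone to flavone closure.

In comparison, the structural logic is more convergent, the mechanism carries more competing paths, and the step count would be roughly three times that of the chosen plan.

Alternative 2: The cut is at O1–C8a and C4–C4a, so that all of ring B comes from an aryne and an enal. The key step would give A4 from the silyl triflate A5 and 3-methylbut-2-enal A6. Fluoride would release the aryne from A5, and the carbonyl group of A6 would add across it, oxygen at C8a and carbon at C4a. The benzoxete would open to an ortho-quinone methide, and oxa-6π electrocyclisation would close O1–C2.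

In its favour, ring B arrives at the chromene oxidation level, so no dehydrogenation is needed, which is better than the chosen plan. The quinone methide is consumed intramolecularly, which is inherently more reliable than bimolecular capture by a gaseous alkene and is also better than the chosen plan. The orientation of the fusion should be fixed by the alkoxy group next to the aryne, the equal of the site control in the chosen plan.

Against it:
- A4 has no C6 acyl group. It would need metalation between the two alkoxy groups (in competition with C8), acetylation and acidic removal of the methoxymethyl group before it meets the route at 7.
- A5 is itself several steps from a simple phenol.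
- Addition across the carbonyl group competes with other aryne pathways and usually wants an excess of the enal.

In comparison, the ring construction is mechanistically the more secure, but ring A is left unfinished and the sequence would be about three times as long.

Alternative 3: Ring A itself is cut, at C8–C8a, C5–C6, C7–C8 and C4a–C5, back to a dihydropyranone diazoketone and an alkynyl ether. The key step would give A7 from the diazoketone A8 and methoxyethyne A9. Irradiation of A8 would give a vinylketene by Wolff rearrangement (C8–C8a). A (2+2) cycloaddition with A9 would give a vinylcyclobutenone (C5–C6, C7–C8). Warming would open it to a dienylketene that closes by 6π electrocyclisation (C4a–C5) and tautomerises to the phenol.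

In its favour, the C5 hydroxyl and C7 methoxy positions follow from the polarity of the ketene and the alkynyl ether, a regiocontrol that is the equal of, or better than, that of the chosen plan. Every bond-forming event is pericyclic and needs no protecting group. The C4 carbonyl of A7 would allow C3=C4 to be installed by reduction and dehydration instead of quinone oxidation, a point in its favour for chemoselectivity.

Against it:
- The ring A pattern that this cascade builds is already purchasable in 1.
- A7 still lacks the C6 acyl group, whose introduction must distinguish C6 from C8, and it carries a carbonyl group that must be removed.
- A8 requires diazo chemistry, A9 is volatile and unstable, and the photolysis scales poorly, so it is clearly the less safe route.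

In comparison, the mechanism is elegant and highly regiocontrolled, but structurally it solves a problem the chosen plan does not have, and it would need ten or more steps.

Key step: step 1

Remark: 10 has no stereocentre; its 1,3-diketone is drawn in the diketo form although the chelated enol should predominate, and 2 is drawn as monomeric formaldehyde although it is charged as paraformaldehyde.

## Route

Step 1
Reactants: 1 1-(2,4-dihydroxy-6-methoxyphenyl)ethanone (2',4'-dihydroxy-6'-methoxyacetophenone); 2 formaldehyde (charged as paraformaldehyde); 3 isobutene (2-methylpropene)
Product: 6 chroman ketone 1-(5-hydroxy-7-methoxy-2,2-dimethyl-3,4-dihydro-2H-chromen-6-yl)ethanone, via hydroxymethyl phenol 4 (not isolated), via ortho-quinone methide 5 (not isolated)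
Conditions: 2 (1.1 equiv), 3 (ca. 20 equiv, condensed into the cooled vessel), NaOAc (0.2 equiv), AcOH (2 equiv), 1,4-dioxane, sealed steel pressure vessel, 100 °C
Reagents that add atoms: none
Why: Formaldehyde released on heating is attacked by C3 of 1 in an ortho-hydroxymethylation (Lederer–Manasse type) to give 4, and loss of water across the new CH2OH and the non-chelated 4-hydroxyl gives the ortho-quinone methide 5. 5 is an electron-poor 1-oxadiene, made more electrophilic by the acetyl group, and should add isobutene in an inverse-electron-demand hetero-Diels–Alder reaction, a concerted but asynchronous (4+2) closure of the pyran ring in which C4–C3 bonding runs ahead, positive charge builds on the tertiary carbon, and that carbon therefore bonds to oxygen (2,2-dimethyl, not 3,3-dimethyl). The closest known reaction type is the three-component Knoevenagel/ortho-quinone methide/hetero-Diels–Alder coupling of acylphloroglucinols with aldehydes and 1,1-disubstituted alkenes, together with the thermal phenol–formaldehyde–olefin chroman synthesis. No stereocentre is formed. Site selectivity should follow from C3 being ortho to both hydroxyls and from the bond fixation imposed by the hydrogen-bonded chelate between the 2-hydroxyl and the acetyl carbonyl, which localises enol character on C3–C4; closure through O4 keeps that hydrogen bond, whereas closure through O2 would give it up. A large excess of isobutene and only a slight excess of formaldehyde are chosen so that capture of 5 by the alkene outruns capture by a second molecule of 1 and a second hydroxymethylation. Rearomatisation of ring A provides the driving force.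

Step 2
Reactants: 6 chroman ketone 1-(5-hydroxy-7-methoxy-2,2-dimethyl-3,4-dihydro-2H-chromen-6-yl)ethanone
Product: 7 chromene ketone 1-(5-hydroxy-7-methoxy-2,2-dimethyl-2H-chromen-6-yl)ethanone
Conditions: DDQ (1.2 equiv), 1,4-dioxane, 90 °C
Reagents that add atoms: none
Why: Quinone dehydrogenation: DDQ should abstract hydride from benzylic C4, whose cation is stabilised by O1, the C5 hydroxyl and the C7 methoxy group, and loss of a C3 proton gives the conjugated chromene. The quaternary C2 blocks any further dehydrogenation, and the hydrogen bond to the acetyl group should make the chelated phenol less prone to oxidation.

Step 3
Reactants: 7 chromene ketone 1-(5-hydroxy-7-methoxy-2,2-dimethyl-2H-chromen-6-yl)ethanone; 8 methyl benzoate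
Product: 10 target diketone 1-(5-hydroxy-7-methoxy-2,2-dimethyl-2H-chromen-6-yl)-3-phenylpropane-1,3-dione, via dilithium enolate-phenoxide 9 (not isolated)
Conditions: LiN(SiMe3)2 (3.5 equiv), THF, −78 to −10 °C; then 8 (1.2 equiv), −78 °C to rt; AcOH quench, 0 °C
Reagents that add atoms: none
Why: Crossed Claisen condensation: excess LiN(SiMe3)2 forms the phenoxide–enolate dianion 9, whose carbon terminus attacks the non-enolisable ester 8, and the further equivalent of base deprotonates the more acidic diketone and pulls the equilibrium forward. The chromene is inert to the base, and the mild AcOH quench avoids acid-induced flavone closure.

## Compound list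

1 | 1-(2,4-dihydroxy-6-methoxyphenyl)ethanone | COc1cc(O)cc(O)c1C(C)=O | starting material
2 | formaldehyde (charged as paraformaldehyde) | C=O | starting material
3 | isobutene (2-methylpropene) | CC(C)=C | starting material
4 | 1-[2,4-dihydroxy-3-(hydroxymethyl)-6-methoxyphenyl]ethanone | COc1cc(O)c(CO)c(O)c1C(C)=O | intermediate
5 | 4-acetyl-5-hydroxy-3-methoxy-6-methylidenecyclohexa-2,4-dien-1-one (ortho-quinone methide) | COC1=CC(=O)C(=C)C(O)=C1C(C)=O | intermediate
6 | 1-(5-hydroxy-7-methoxy-2,2-dimethyl-3,4-dihydro-2H-chromen-6-yl)ethanone | COc1cc2OC(C)(C)CCc2c(O)c1C(C)=O | intermediate
7 | 1-(5-hydroxy-7-methoxy-2,2-dimethyl-2H-chromen-6-yl)ethanone | COc1cc2OC(C)(C)C=Cc2c(O)c1C(C)=O | intermediate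
8 | methyl benzoate | COC(=O)c1ccccc1 | starting material
9 | dilithium 6-(1-oxidoethenyl)-7-methoxy-2,2-dimethyl-2H-chromen-5-olate | [Li+].[Li+].COc1cc2OC(C)(C)C=Cc2c([O-])c1C(=C)[O-] | intermediate
10 | 1-(5-hydroxy-7-methoxy-2,2-dimethyl-2H-chromen-6-yl)-3-phenylpropane-1,3-dione | COc1cc2c(c(O)c1C(=O)CC(=O)c1ccccc1)C=CC(C)(C)O2 | target

## Step count and risk assessment

Total step count: 3. Longest linear sequence: 3 steps (1 to 6 to 7 to 10); 2, 3 and 8 are purchased.

The least certain steps are step 1 (the key step), step 2 and step 3, in that order.

For step 1, the key step, there are three likely failures.
- The transient quinone methide 5 may be captured by a second molecule of the very electron-rich arene 1 (methylene bridging), or a second hydroxymethylation may occur, because the unactivated alkene is volatile and partly in the headspace.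
- Formaldehyde may attack the other free ring carbon, between hydroxyl and methoxy, or ring closure may run through the chelated hydroxyl. Either would lead to a regioisomeric chroman.
- Acid-promoted Prins-type consumption of formaldehyde by isobutene may compete.

The orientation of 6 should be checked by looking for an NOE between the methoxy protons and the lone aromatic proton and for a strongly hydrogen-bonded hydroxyl signal.

The fallback sets out from 1 and comes back to the route at 7. Compound 1 would be heated with 3-methylbut-2-enal A6 and catalytic ethylenediammonium diacetate in toluene at reflux. Condensation at C3 and loss of water should give the dienone 4-acetyl-5-hydroxy-3-methoxy-6-(3-methylbut-2-en-1-ylidene)cyclohexa-2,4-dien-1-one F1, which should close by oxa-6π electrocyclisation directly to 7. The alkene carbons are then delivered within the aldehyde, so no bimolecular trapping is needed and step 2 is not required. The cost is that the three-component assembly is given up.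

For step 2, the most likely failure is that, after hydride loss, the C4 cation sheds the C5 hydroxyl proton and behaves as a quinone methide that adds the reduced quinone or another phenol. The acetyl group may also slow hydride transfer so that forcing conditions cause over-oxidation.

The fallback sets out from 6 and comes back to the route at 7. Acetylation (Ac2O, DMAP, pyridine) would give 6-acetyl-7-methoxy-2,2-dimethyl-3,4-dihydro-2H-chromen-5-yl acetate F2. Radical benzylic bromination (NBS, AIBN, PhCF3, 80 °C) would give racemic 6-acetyl-4-bromo-7-methoxy-2,2-dimethyl-3,4-dihydro-2H-chromen-5-yl acetate F3. Dehydrobromination with DBU in toluene would give 6-acetyl-7-methoxy-2,2-dimethyl-2H-chromen-5-yl acetate F4. Methanolysis of the acetate (catalytic K2CO3, MeOH) would return 7.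

For step 3, the most likely failure is sluggish C-acylation of the hindered dianion 9 by an ester, so that O-benzoylation of the phenoxide competes or 7 is left unchanged. Cyclodehydration of the product to the flavone is a further risk if work-up or chromatography is acidic.

The fallback sets out from 7 and comes back to the route at 10 by a Baker–Venkataraman sequence. O-Benzoylation (benzoyl chloride, pyridine) would give 6-acetyl-7-methoxy-2,2-dimethyl-2H-chromen-5-yl benzoate F5. Treatment with KOH in pyridine at 50 °C, followed by an AcOH work-up, should transfer the benzoyl group from oxygen to the enolate carbon and give 10.

## Further compounds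

F1 | step 1 | 4-acetyl-5-hydroxy-3-methoxy-6-(3-methylbut-2-en-1-ylidene)cyclohexa-2,4-dien-1-one (exocyclic alkene geometry not fixed) | COC1=CC(=O)C(=CC=C(C)C)C(O)=C1C(C)=O
F2 | step 2 | 6-acetyl-7-methoxy-2,2-dimethyl-3,4-dihydro-2H-chromen-5-yl acetate | COc1cc2OC(C)(C)CCc2c(OC(C)=O)c1C(C)=O
F3 | step 2 | 6-acetyl-4-bromo-7-methoxy-2,2-dimethyl-3,4-dihydro-2H-chromen-5-yl acetate (racemic) | COc1cc2OC(C)(C)CC(Br)c2c(OC(C)=O)c1C(C)=O
F4 | step 2 | 6-acetyl-7-methoxy-2,2-dimethyl-2H-chromen-5-yl acetate | COc1cc2OC(C)(C)C=Cc2c(OC(C)=O)c1C(C)=O
F5 | step 3 | 6-acetyl-7-methoxy-2,2-dimethyl-2H-chromen-5-yl benzoate | COc1cc2OC(C)(C)C=Cc2c(OC(=O)c3ccccc3)c1C(C)=O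
A1 | alternative 1 | 1-(5-hydroxy-7-methoxy-2,2-dimethyl-2H-chromen-6-yl)-2-(2-phenyl-1,3-dioxolan-2-yl)ethanone | COc1cc2OC(C)(C)C=Cc2c(O)c1C(=O)CC1(OCCO1)c1ccccc1
A2 | alternative 1 | 7-methoxy-2,2-dimethyl-6-(trimethylsilyl)-2H-chromen-5-yl trifluoromethanesulfonate | COc1cc2OC(C)(C)C=Cc2c(OS(=O)(=O)C(F)(F)F)c1[Si](C)(C)C
A3 | alternative 1 | 2-(2-phenyl-1,3-dioxolan-2-yl)acetic acid | OC(=O)CC1(OCCO1)c1ccccc1
A4 | alternative 2 | 7-methoxy-5-(methoxymethoxy)-2,2-dimethyl-2H-chromene | COCOc1cc(OC)cc2OC(C)(C)C=Cc12
A5 | alternative 2 | 5-methoxy-3-(methoxymethoxy)-2-(trimethylsilyl)phenyl trifluoromethanesulfonate | COCOc1cc(OC)cc(OS(=O)(=O)C(F)(F)F)c1[Si](C)(C)C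
A6 | alternative 2 | 3-methylbut-2-enal | CC(C)=CC=O
A7 | alternative 3 | 5-hydroxy-7-methoxy-2,2-dimethylchroman-4-one | COc1cc(O)c2C(=O)CC(C)(C)Oc2c1
A8 | alternative 3 | 6-(2-diazoacetyl)-2,2-dimethyl-2,3-dihydro-4H-pyran-4-one | CC1(C)CC(=O)C=C(O1)C(=O)C=[N+]=[N-]
A9 | alternative 3 | methoxyethyne | COC#C
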